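The readings stem from a simulated flask on assumed constants; the scatter is artificial.

At late times the oak run still read 0 % product at 8.00 h, less than the 14 % of the alder run at 8.00 h, at the same temperature.

| flask | starting material | free enzyme | impurity | temperature | remark | time |
|---|---|---|---|---|---|---|
| alder | 0.034 M | 1.9 µM | 1.3 µM | 18 °C | run made earlier |  |
| larch | 0.075 M | 1.9 µM | 1.3 µM | 34 °C | run made earlier |  |
| oak | 0.050 M | 1.9 µM | 2.6 µM | 18 °C | run made earlier |  |
| winter | 0.050 M | 1.9 µM | 1.3 µM |  | at 40 °C until 3.0 h, from then on at 10 °C | 10 h |
| noon | 0.050 M | 1.9 µM | 1.3 µM | 10 °C |  | 10 h |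
| dusk | 0.050 M | 1.9 µM | 1.3 µM | 40 °C |  | 10 h |
| spring | 0.050 M | 1.9 µM | 1.3 µM | 25 °C |  | 10 h |

| run | time / h | product / % | starting material / % |
|---|---|---|---|
| alder | 0.500 | 1 | 99 |
| alder | 1.50 | 0 | 95 |
| alder | 3.00 | 8 | 95 |
| alder | 4.00 | 6 | 93 |
| alder | 6.00 | 9 | 91 |
| alder | 8.00 | 14 | 87 |
| larch | 0.167 | 1 | 97 |
| larch | 0.500 | 2 | 100 |
| larch | 1.00 | 0 | 99 |
| larch | 1.33 | 3 | 97 |
| larch | 2.00 | 3 | 97 |
| larch | 2.50 | 2 | 97 |
| oak | 0.667 | 0 | 99 |
| oak | 1.33 | 0 | 100 |
| oak | 2.50 | 1 | 100 |
| oak | 4.00 | 1 | 102 |
| oak | 8.00 | 0 | 100 |

(standard deviation of a reading: 1.5 percentage points)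

1. the flask that comes out highest in amount of product, in percent of the starting material charged, or "all alike" when all lie within 1.5 percentage points (winter / noon / dusk / spring / all alike)
2. product at the end, in percent of the starting material charged, winter
3. product at the end, in percent of the starting material charged, noon
4. product at the end, in percent of the starting material charged, dusk
5. product at the end, in percent of the starting material charged, spring

1. Impurity. I took its binding to free enzyme as a fast step, one to one, and as over before the first reading. In the oak run the subtraction c(free enzyme) − c(impurity) is negative, −0.700 µM, and oak's readings stayed near zero.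

2. The quantity. In the four asked flasks impurity is the limiting reagent of that binding, at 1.3 µM against 1.9 µM. 0.600 µM is therefore the working enzyme, the free enzyme left after the titration. That is 31.6 % of the charge.

3. Enzyme charge. By hand, with impurity held at 1.3 µM, every extra bit of charge goes to the working enzyme. With these charges, one per cent more enzyme charged gives 3.17 per cent more working enzyme.

4. Temperature. By hand, the subtraction does not change with temperature, since it counts charges. The rate per working enzyme can change. Alder's last reading at 18 °C gave an average of 0.595 mM/h since the start, and larch's last reading at 34 °C gave 0.600 mM/h. But that larch reading of 2 % carries a scatter of 1.5 percentage points, and larch also had more starting material, so I read no temperature effect from this pair.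

5. Time. By hand, a steady flask gains in proportion to the hours. Larch read 3 % at 1.33 h and 2 % at 2.50 h, within the scatter of 1.5 points, and it was not followed further.

The forecast named spring and gave 3 % for winter, 8 % for noon, 2.5 % for dusk and 11 % for spring. On larch it said “which I read as thermal death of the enzyme”.

The flasks gave 10.4 % in winter, 8.85 % in noon, 12.9 % in dusk and 17.7 % in spring, the highest.

    free enzyme + impurity → spent catalyst (k = 2.60 × 10⁵ /M/min, Ea = 18.0 kJ/mol)
    starting material + free enzyme → product + free enzyme, rate k2*[starting material]^2*[free enzyme]/(1 + ([starting material]/Kh2)^2) (20.0 mM, k = 75000 /M²/min, Ea = 35.0 kJ/mol)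
    free enzyme → unfolded enzyme (k = 1.20 × 10⁻⁴ /min, Ea = 185 kJ/mol)
    (constants at 25 °C)

Dusk parted most from the forecast: it still held 8.54 % of its enzyme free at 5.00 h, with 10.2 % product. In noon, free enzyme stood at 31.5 % of the charge at 10.0 h, which is 0.599 µM against the 0.600 µM I had subtracted. A neighbour of spring charged with 3.2 × 10⁻⁶ M of free enzyme has 1.90 µM of working enzyme, 3.17 times spring's, and it reached 50.1 % product at 10.0 h.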